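**Retrosynthetic overview** (ring A = benzene ring of the isochromanone, ring B = lactol, ring C = benzoate ring)
- Ring B is formed last. It is opened to the (4S)-keto acid. Closure is reversible, so C3 is set thermodynamically by C4.
- The ester is cut at the CH2–O bond, not at the acyl–O bond. This gives a terminal α-diazoketone and free 2,4-dihydroxy-3,5,6-trimethylbenzoic acid.
- The diazoketone comes from the 6-CH3 of a resorcylate by lateral carboxylation (C3), enantioselective C-methyl transfer (C4) and CH2N2 (the CH2O carbon).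
- Rings A and C are formed first, in one flask. Both derive from a single 5,6-dimethylresorcylate, made by Claisen union of two β-keto esters and aldol aromatisation of the C-methylated tetraketide. Ring C then needs only one more C-methyl group.

Assumption: the SMILES is read as (3R,4S) with 3-OH and 4-CH3 trans, and the (R,R)-tetraamine of step 4 is taken to give the (S)-acid as in the phenylacetic acid series (otherwise its antipode is used).

**Step 1**
Reactants: 1 benzyl acetoacetate; 2 ethyl 2-methylacetoacetate (racemic)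
Product: 4 benzyl 2,4-dihydroxy-5,6-dimethylbenzoate, via triketo ester 3 (not isolated)
Conditions: 1 (2 equiv): NaH, then n-BuLi, THF, 0 °C; add Na enolate of 2 (NaH, THF, 0 °C); 0 °C → rt; 1 M HCl; then Na2B4O7 buffer (pH 9.2)–THF, rt
Reagents that add atoms: none
Why: γ-Acylation of a β-keto ester dianion (Weiler/Harris chemistry) by the ester group of the pre-formed enolate of 2 assembles the C-methylated tetraketide 3, in which the most acidic carbon C2 adds to the terminal C7 methyl ketone (aldol condensation, loss of one water, enolisation) while the rival Claisen closure is blocked because it would leave C6 quaternary, so the polyketide-type aromatisation gives resorcylate 4 and erases the labile centre of 2.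

**Step 2**
Reactants: 4 benzyl 2,4-dihydroxy-5,6-dimethylbenzoate
Product: 6 benzyl 2-(benzyloxy)-4-methoxy-5,6-dimethylbenzoate, via monomethyl ether 5 (not isolated)
Conditions: K2CO3, MeI (1.0 equiv), DMF, rt; then BnBr (1.3 equiv), 60 °C
Reagents that add atoms: iodomethane, CI; benzyl bromide, BrCc1ccccc1
Why: Williamson etherification under substrate control: the 4-OH is free and is methylated at rt, whereas the 2-OH is hydrogen-bonded to the ester carbonyl and is benzylated only on heating.

**Step 3**
Reactants: 6 benzyl 2-(benzyloxy)-4-methoxy-5,6-dimethylbenzoate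
Product: 7 2-[3-(benzyloxy)-2-(benzyloxycarbonyl)-5-methoxy-6-methylphenyl]acetic acid
Conditions: LiN(iPr)2 (2.5 equiv), THF, −78 °C; CO2 (g), −78 → 0 °C; 1 M HCl
Reagents that add atoms: carbon dioxide, O=C=O
Why: Lateral lithiation of an ortho-toluate: only the 6-CH3 gives an ester-stabilised o-quinodimethane-type enolate (the 5-CH3 cannot), and its carboxylation installs C3 with the same polarity as the chain-extending Claisen step of the polyketide pathway.

**Step 4**
Reactants: 7 2-[3-(benzyloxy)-2-(benzyloxycarbonyl)-5-methoxy-6-methylphenyl]acetic acid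
Product: 8 (2S)-2-[3-(benzyloxy)-2-(benzyloxycarbonyl)-5-methoxy-6-methylphenyl]propanoic acid
Conditions: (R,R)-N,N'-bis(1-phenyl-2-piperidinoethyl)propane-1,3-diamine (1.05 equiv), n-BuLi (4.0 equiv), THF, 0 °C; 7; MeI, −78 °C; 1 M HCl (tetraamine recovered by extraction)
Reagents that add atoms: iodomethane, CI
Why: Enantioselective alkylation of an arylacetic acid enediolate held in a mixed aggregate with a C2-symmetric chiral dilithium amide (a non-covalent, recoverable auxiliary), the laboratory counterpart of C-methyl transfer: MeI reaches only the open face of the enediolate and sets C4 as (S), and the alkylated carboxylate is not deprotonated again at −78 °C.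

**Step 5**
Reactants: 8 (2S)-2-[3-(benzyloxy)-2-(benzyloxycarbonyl)-5-methoxy-6-methylphenyl]propanoic acid
Product: 10 benzyl 2-(benzyloxy)-6-[(2S)-4-diazo-3-oxobutan-2-yl]-4-methoxy-5-methylbenzoate, via mixed carbonic anhydride 9 (not isolated)
Conditions: i-BuOCOCl, N-methylmorpholine, THF, −20 °C; CH2N2, Et2O, −20 → 0 °C
Reagents that add atoms: diazomethane, C=[N+]=[N-]
Why: First stage of the Arndt–Eistert sequence (acylation of diazomethane by a mixed carbonic anhydride): the conditions are cold and essentially non-basic, so the (S) centre, whose twisted di-ortho-substituted aryl group gives little enolate stabilisation, is retained.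

**Step 6**
Reactants: 4 benzyl 2,4-dihydroxy-5,6-dimethylbenzoate
Product: 12 benzyl 3-formyl-2,4-dihydroxy-5,6-dimethylbenzoate, via iminium chloride 11 (not isolated)
Conditions: POCl3, DMF, MeCN, 0 °C → rt; H2O, 40 °C
Reagents that add atoms: N,N-dimethylformamide, CN(C)C=O; water, O
Why: Vilsmeier–Haack formylation: C3, flanked by two OH groups, is the only unsubstituted and the most nucleophilic ring position of 4, and hydrolysis of iminium salt 11 gives the aldehyde.

**Step 7**
Reactants: 12 benzyl 3-formyl-2,4-dihydroxy-5,6-dimethylbenzoate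
Product: 13 2,4-dihydroxy-3,5,6-trimethylbenzoic acid
Conditions: H2 (3 atm), 10% Pd/C, EtOAc–AcOH, rt
Reagents that add atoms: none
Why: Catalytic hydrogenolysis does two jobs at once: the doubly ortho-hydroxylated aryl aldehyde is reduced via the benzylic alcohol to the third C-methyl group, and the benzyl ester is cleaved to the free acid.

**Step 8**
Reactants: 10 benzyl 2-(benzyloxy)-6-[(2S)-4-diazo-3-oxobutan-2-yl]-4-methoxy-5-methylbenzoate; 13 2,4-dihydroxy-3,5,6-trimethylbenzoic acid
Product: 14 benzyl 2-(benzyloxy)-6-[(2S)-4-(2,4-dihydroxy-3,5,6-trimethylbenzoyloxy)-3-oxobutan-2-yl]-4-methoxy-5-methylbenzoate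
Conditions: Cu(acac)2 (5 mol %), ClCH2CH2Cl, 60 °C
Reagents that add atoms: none
Why: Copper-carbenoid O–H insertion of a carboxylic acid into a terminal α-diazoketone forms the CH2–O bond, so the di-ortho-substituted acid acts as the nucleophile and never has to be activated; its acidic CO2H outcompetes the chelated 2-OH and the hindered 4-OH, and C4 is not touched.

**Step 9**
Reactants: 14 benzyl 2-(benzyloxy)-6-[(2S)-4-(2,4-dihydroxy-3,5,6-trimethylbenzoyloxy)-3-oxobutan-2-yl]-4-methoxy-5-methylbenzoate
Product: 16 [(3R,4S)-3,8-dihydroxy-6-methoxy-4,5-dimethyl-1-oxo-3,4-dihydro-1H-isochromen-3-yl]methyl 2,4-dihydroxy-3,5,6-trimethylbenzoate, via open keto acid 15 (not isolated)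
Conditions: H2 (1 atm), 10% Pd/C, EtOAc, rt
Reagents that add atoms: none
Why: Hydrogenolysis of both benzyl groups under neutral conditions frees keto acid 15, which closes by ring–chain tautomerism (addition of the carboxyl group to the C3 ketone), the counterpart of the chain-release step; closure is reversible, so C3 ends under thermodynamic control with 4-CH3 pseudo-axial (avoiding the peri 5-CH3), 3-OH axial and anti to it (anomeric effect) and the CH2O-acyl arm equatorial, which is (3R) for (4S).

**Compound list**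
1 | benzyl acetoacetate | CC(=O)CC(=O)OCc1ccccc1 | starting material
2 | ethyl 2-methylacetoacetate (racemic) | CCOC(=O)C(C)C(C)=O | starting material
3 | benzyl 6-methyl-3,5,7-trioxooctanoate | CC(=O)C(C)C(=O)CC(=O)CC(=O)OCc1ccccc1 | intermediate
4 | benzyl 2,4-dihydroxy-5,6-dimethylbenzoate | Cc1c(O)cc(O)c(C(=O)OCc2ccccc2)c1C | intermediate
5 | benzyl 2-hydroxy-4-methoxy-5,6-dimethylbenzoate | COc1cc(O)c(C(=O)OCc2ccccc2)c(C)c1C | intermediate
6 | benzyl 2-(benzyloxy)-4-methoxy-5,6-dimethylbenzoate | COc1cc(OCc2ccccc2)c(C(=O)OCc2ccccc2)c(C)c1C | intermediate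
7 | 2-[3-(benzyloxy)-2-(benzyloxycarbonyl)-5-methoxy-6-methylphenyl]acetic acid | COc1cc(OCc2ccccc2)c(C(=O)OCc2ccccc2)c(CC(=O)O)c1C | intermediate
8 | (2S)-2-[3-(benzyloxy)-2-(benzyloxycarbonyl)-5-methoxy-6-methylphenyl]propanoic acid | COc1cc(OCc2ccccc2)c(C(=O)OCc2ccccc2)c([C@H](C)C(=O)O)c1C | intermediate
9 | mixed isobutyl carbonic anhydride of 8 | COc1cc(OCc2ccccc2)c(C(=O)OCc2ccccc2)c([C@H](C)C(=O)OC(=O)OCC(C)C)c1C | intermediate
10 | benzyl 2-(benzyloxy)-6-[(2S)-4-diazo-3-oxobutan-2-yl]-4-methoxy-5-methylbenzoate | COc1cc(OCc2ccccc2)c(C(=O)OCc2ccccc2)c([C@H](C)C(=O)C=[N+]=[N-])c1C | intermediate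
11 | [3-(benzyloxycarbonyl)-2,6-dihydroxy-4,5-dimethylphenyl]methylidene(dimethyl)ammonium chloride | C[N+](C)=Cc1c(O)c(C)c(C)c(C(=O)OCc2ccccc2)c1O.[Cl-] | intermediate
12 | benzyl 3-formyl-2,4-dihydroxy-5,6-dimethylbenzoate | O=Cc1c(O)c(C)c(C)c(C(=O)OCc2ccccc2)c1O | intermediate
13 | 2,4-dihydroxy-3,5,6-trimethylbenzoic acid | Cc1c(O)c(C)c(O)c(C(=O)O)c1C | intermediate
14 | benzyl 2-(benzyloxy)-6-[(2S)-4-(2,4-dihydroxy-3,5,6-trimethylbenzoyloxy)-3-oxobutan-2-yl]-4-methoxy-5-methylbenzoate | COc1cc(OCc2ccccc2)c(C(=O)OCc2ccccc2)c([C@H](C)C(=O)COC(=O)c2c(C)c(C)c(O)c(C)c2O)c1C | intermediate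
15 | 2-[(2S)-4-(2,4-dihydroxy-3,5,6-trimethylbenzoyloxy)-3-oxobutan-2-yl]-6-hydroxy-4-methoxy-3-methylbenzoic acid | COc1cc(O)c(C(=O)O)c([C@H](C)C(=O)COC(=O)c2c(C)c(C)c(O)c(C)c2O)c1C | intermediate
16 | [(3R,4S)-3,8-dihydroxy-6-methoxy-4,5-dimethyl-1-oxo-3,4-dihydro-1H-isochromen-3-yl]methyl 2,4-dihydroxy-3,5,6-trimethylbenzoate | COc1cc(O)c2c(c1C)[C@H](C)[C@](O)(COC(=O)c1c(C)c(C)c(O)c(C)c1O)OC2=O | target

**Step count**
Total step count: 9.
Longest linear sequence: 7 (steps 1, 2, 3, 4, 5, 8, 9).

**Steps most likely to fail**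

*Step 1.* Two enolates have to react with each other, proton exchange between them can scramble the partners, and the ester of 2 is hindered. The fallback sets out from 1 and comes back at 3. The chain is grown one ketide at a time instead of by a convergent union. The dianion of 1 is acylated by N-methoxy-N-methylpropanamide to benzyl 3,5-dioxoheptanoate F1. The trianion of F1 (LiN(iPr)2, 3.3 equiv, THF, −78 → 0 °C) is acetylated at its terminal carbanion by N-methoxy-N-methylacetamide, which gives 3. Compound 3 is then aromatised to 4 as before.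

*Step 4.* The di-ortho-substituted aryl group and the neighbouring ester may disturb the mixed aggregate and lower the ee. The enediolate oxygen may also attack the ortho ester. The fallback sets out from 7 and comes back at 8. A covalent auxiliary replaces the non-covalent one.
- Acid 7 is converted (t-BuCOCl, Et3N) into the pivalic mixed anhydride F2.
- F2 acylates lithiated (S)-4-benzyl-1,3-oxazolidin-2-one to give the arylacetyl imide F3.
- Evans alkylation (NaN(SiMe3)2, MeI, THF, −78 °C) of the chelated Z-enolate, on the face away from the benzyl group, gives the (S)-methylated imide F4.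
- LiOH/H2O2 releases 8. The hindered benzyl benzoate survives.

*Step 8.* The carbenoid may attack the ortho ester carbonyl or the aryl ring, or insert into a phenol. The fallback sets out from 10 and comes back at 14. An ionic displacement replaces the carbenoid. HBr (48 % aq, Et2O, 0 °C) turns 10 into the (S)-α-bromoketone F5. The potassium carboxylate of 13 (KHCO3, 1 equiv, DMF, rt; the phenols stay protonated) displaces bromide by SN2 and gives 14.

**Further compounds**
F1 | step 1 | benzyl 3,5-dioxoheptanoate | CCC(=O)CC(=O)CC(=O)OCc1ccccc1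
F2 | step 4 | pivalic mixed anhydride of 7 | COc1cc(OCc2ccccc2)c(C(=O)OCc2ccccc2)c(CC(=O)OC(=O)C(C)(C)C)c1C
F3 | step 4 | benzyl 2-(benzyloxy)-6-{2-[(4S)-4-benzyl-2-oxo-1,3-oxazolidin-3-yl]-2-oxoethyl}-4-methoxy-5-methylbenzoate | COc1cc(OCc2ccccc2)c(C(=O)OCc2ccccc2)c(CC(=O)N2[C@@H](Cc3ccccc3)COC2=O)c1C
F4 | step 4 | benzyl 2-(benzyloxy)-6-{(2S)-1-[(4S)-4-benzyl-2-oxo-1,3-oxazolidin-3-yl]-1-oxopropan-2-yl}-4-methoxy-5-methylbenzoate | COc1cc(OCc2ccccc2)c(C(=O)OCc2ccccc2)c([C@H](C)C(=O)N2[C@@H](Cc3ccccc3)COC2=O)c1C
F5 | step 8 | benzyl 2-(benzyloxy)-6-[(2S)-4-bromo-3-oxobutan-2-yl]-4-methoxy-5-methylbenzoate | COc1cc(OCc2ccccc2)c(C(=O)OCc2ccccc2)c([C@H](C)C(=O)CBr)c1C
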